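**Retrosynthetic overview**

1. Feature: the core is a 5,6,7,8-tetrahydro-1H-isochromen-8-one, a carbocycle C4a–C5–C6–C7–C8–C8a fused to the pyran O2/C1/C3/C4. Its tertiary C7 oxygen carries a benzoate with oxygen on C2′ and C4′ and methyl on C6′, which is a folded tetraketide. The arene can therefore be grown on O7 from an open 3,5,7-trioxooctanoyl chain, and no di-ortho-substituted aroyl group has to be forced onto O7.
2. Last disconnections: the two silyl ethers, the C2′ O-methyl group and a temporary C4′ silyl ether. Before them come the benzene ring (C1′–C6′ aldol, aromatisation) and the O7–acyl bond (acylketene from a diketo-dioxinone), which lead back to the O6-silylated bicyclic α-ketol.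
3. Pyran ring: O2–C3 closure of a 2-(hydroxymethyl)-3-pentenynyl cyclohexenone. C8a–C1 comes from a hydroxymethyl Stille coupling. C4a–C4 comes from acetylide addition to a 2-iodoenone and an oxidative 1,3-transposition that places the carbonyl on C8, so no dehydrogenation is needed.
4. Carbocycle and both stereocentres come from (R)-carvone. Its carbonyl carbon becomes C6 (Luche reduction) and its methyl-bearing alkene carbon becomes C7 (hydroxyl-directed epoxidation, cis to O6). The isopropenyl-bearing carbon is cut down to the C4a ketone, and E1cB opening of the epoxide gives the γ-hydroxy enone.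
5. Order of rings: carbocycle (chiral pool), then the pyran ring, then the benzene ring.

Key step: step 13

Remark: atoms of all intermediates carry the isochromene numbers of the target atoms they become. (E)-Pent-3-en-1-yne is taken as the pure E isomer, and no step touches its geometry.

**Route**

Step 1
Reactants: 1 (R)-carvone
Product: 2 (1R,5R)-cis-carveol (hydroxyl cis to isopropenyl)
Conditions: NaBH4, CeCl3·7H2O, MeOH, −20 to 0 °C
Reagents that add atoms: none
Why: Luche reduction: the cerium-modified borohydride adds 1,2 and from the axial direction to the half-chair that keeps the isopropenyl group equatorial, so the new C6 carbinol should be equatorial and cis to that group (1R), the sense needed for 6R in the target.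

Step 2
Reactants: 2 (1R,5R)-cis-carveol
Product: 3 cis-carveol 1,2-epoxide (hydroxyl/epoxide oxygen/isopropenyl all on one ring face)
Conditions: VO(acac)2 (2 mol %), t-BuOOH, CH2Cl2, 0 °C to rt
Reagents that add atoms: tert-butyl hydroperoxide, CC(C)(C)OO
Why: Vanadium-catalysed hydroxyl-directed epoxidation: the alkoxide-bound peroxovanadium species passes oxygen to the neighbouring C7=C8 alkene on the face of O6, which sets the C7–O bond cis to O6 (7R of the target) and spares the unbound isopropenyl alkene.

Step 3
Reactants: 3 cis-carveol 1,2-epoxide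
Product: 4 O6-tert-butyldimethylsilyl ether of 3
Conditions: TBSCl, imidazole, DMAP (5 mol %), DMF, rt to 40 °C
Reagents that add atoms: tert-butyldimethylsilyl chloride, CC(C)(C)[Si](C)(C)Cl
Why: Imidazole-promoted silylation of the only hydroxyl group under non-acidic conditions that leave the epoxide closed, giving the O6 protecting group that stays until the last step.

Step 4
Reactants: 4 O6-TBS epoxide
Product: 7 β,γ-epoxy ketone 5-(tert-butyldimethylsilyloxy)-6-methyl-7-oxabicyclo[4.1.0]heptan-3-one (silyloxy cis to epoxide oxygen), via methoxy hydroperoxide 5 (not isolated), via TEMPO ether 6 (not isolated)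
Conditions: O3, MeOH, −78 °C; FeSO4·7H2O, TEMPO, −78 °C to rt; magnesium bis(monoperoxyphthalate) hexahydrate, rt
Reagents that add atoms: TEMPO, CC1(C)CCCC(C)(C)N1[O] (supplies the C4a carbonyl oxygen of 7); ozone, [O-][O+]=O, and methanol, CO (atoms kept only in 5)
Why: Oxodealkenylation, a known one-pot sequence for terpene isopropenyl groups (Criegee ozonolysis in methanol, one-electron reduction of the hydroperoxide by divalent iron, β-scission to the C4a radical, capture by TEMPO, peracid-induced fragmentation of the alkoxyamine), turns C4a into a ketone; the stereocentre lost there has done its work and the radical is not adjacent to the epoxide, so C6 and C7 stay as set.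

Step 5
Reactants: 7 β,γ-epoxy ketone
Product: 9 (4S,5R)-5-(tert-butyldimethylsilyloxy)-4-methyl-4-(trimethylsilyloxy)cyclohex-2-en-1-one, via hydroxy enone 8 (not isolated)
Conditions: DBU (10 mol %), CH2Cl2, 0 °C; then N-(trimethylsilyl)imidazole, 0 °C to rt
Reagents that add atoms: N-(trimethylsilyl)imidazole, C[Si](C)(C)n1ccnc1
Why: Base-catalysed E1cB isomerisation of a β,γ-epoxy ketone: enolisation toward C8a breaks the strained C8–O bond much faster than the C5 enolate could expel silyloxide, the C7–O bond is not touched so C7 keeps its configuration, and silylation in the same flask masks the new tertiary allylic alcohol for steps 7 and 8.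

Step 6
Reactants: 9 bis-silylated enone
Product: 10 (4S,5R)-5-(tert-butyldimethylsilyloxy)-2-iodo-4-methyl-4-(trimethylsilyloxy)cyclohex-2-en-1-one
Conditions: I2, pyridine–CH2Cl2, 0 °C to rt
Reagents that add atoms: iodine, II
Why: Baylis–Hillman-type α-iodination of an enone (reversible addition of pyridine at C8, iodination of the enolate at C8a, loss of pyridinium), known to tolerate a quaternary γ-carbon, under a base too weak to eliminate the C6 silyloxy group.

Step 7
Reactants: 10 iodoenone; 11 (E)-pent-3-en-1-yne
Product: 13 (4S,5R)-5-(tert-butyldimethylsilyloxy)-2-iodo-4-methyl-1-[(E)-pent-3-en-1-ynyl]-4-(trimethylsilyloxy)cyclohex-2-en-1-ol (both C1 epimers), via lithium acetylide 12 (not isolated)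
Conditions: 11 (slight excess), n-BuLi, THF, −78 °C; then 10, −78 °C; aq NH4Cl
Reagents that add atoms: n-butyllithium, [Li]CCCC (lithium, kept only in 12)
Why: 1,2-Addition of a hard and weakly basic lithium acetylide to the iodine-activated enone carbonyl forms the C4a–C4 bond without iodine–lithium exchange, and the new C4a carbinol centre may form as a mixture because it becomes sp2 in step 8.

Step 8
Reactants: 13 tertiary alcohol
Product: 14 (5R,6R)-5-(tert-butyldimethylsilyloxy)-2-iodo-6-methyl-3-[(E)-pent-3-en-1-ynyl]-6-(trimethylsilyloxy)cyclohex-2-en-1-one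
Conditions: pyridinium chlorochromate, NaOAc, 4 Å molecular sieves, CH2Cl2, rt
Reagents that add atoms: pyridinium chlorochromate, c1cc[nH+]cc1.[O-][Cr](=O)(=O)Cl (the C8 carbonyl oxygen comes from chromate, the C4a hydroxyl oxygen leaves with chromium)
Why: Babler–Dauben oxidative transposition: the chromate ester of the tertiary allylic and propargylic alcohol shifts [3,3] to C8 and is oxidised there, which is driven by the tetrasubstituted C4a=C8a alkene conjugated to the alkyne and the new carbonyl, while the silylated O7 cannot form a competing chromate ester.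

Step 9
Reactants: 14 iodo enynone
Product: 15 (5R,6R)-5-(tert-butyldimethylsilyloxy)-2-(hydroxymethyl)-6-methyl-3-[(E)-pent-3-en-1-ynyl]-6-(trimethylsilyloxy)cyclohex-2-en-1-one
Conditions: Bu3SnCH2OH, Pd(PPh3)4 (5 mol %), dioxane, 80 °C
Reagents that add atoms: (tributylstannyl)methanol, CCCC[Sn](CCCC)(CCCC)CO
Why: Stille coupling with oxygen-assisted transfer of the hydroxymethyl group from tin: α-iodoenones add readily to zerovalent palladium and the neutral medium leaves both silyl ethers and the enynone intact.

Step 10
Reactants: 15 hydroxymethyl enynone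
Product: 17 (6R,7R)-6-(tert-butyldimethylsilyloxy)-7-hydroxy-7-methyl-3-[(E)-prop-1-enyl]-5,6,7,8-tetrahydro-1H-isochromen-8-one, via dienaminone 16 (not isolated)
Conditions: Et2NH, THF, rt; concentrate; then AcOH–THF–H2O, rt
Reagents that add atoms: diethylamine, CCNCC (kept only in 16)
Why: Conjugate 1,6-addition of the secondary amine fixes the electrophilic site at C3, the δ-carbon of the en-ynone, and on acidification the C1 hydroxyl adds to the C3 iminium carbon in a 6-exo-trig closure and expels the amine, so the six-membered pyran and not the five-membered alkylidene dihydrofuran should form; the same medium hydrolyses the tertiary trimethylsilyl ether while the hindered secondary TBS ether stays.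

Step 11
Reactants: 18 2,2,6-trimethyl-4H-1,3-dioxin-4-one
Product: 19 2,2-dimethyl-6-(2-oxopropyl)-4H-1,3-dioxin-4-one
Conditions: LiN(SiMe3)2, THF, −78 °C; AcCl, −78 °C
Reagents that add atoms: acetyl chloride, CC(=O)Cl
Why: Vinylogous Claisen-type acylation: the lithium dienolate of the dioxinone reacts at its γ-carbon (the C6 methyl group) with the acid chloride, a standard entry to keto-dioxinones.

Step 12
Reactants: 19 keto-dioxinone
Product: 20 2,2-dimethyl-6-(2,4-dioxopentyl)-4H-1,3-dioxin-4-one
Conditions: LiN(i-Pr)2 (3 equiv), THF, −78 °C; N-methoxy-N-methylacetamide, −78 to −10 °C; aq HCl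
Reagents that add atoms: N-methoxy-N-methylacetamide, CC(=O)N(C)OC
Why: Claisen condensation of the dianion: the second, less stabilised carbanion at the terminal methyl group is the more nucleophilic site, and the stable tetrahedral Weinreb adduct prevents a second addition.

Step 13
Reactants: 17 bicyclic α-ketol (O6 TBS); 20 diketo-dioxinone
Product: 23 (6R,7R)-6-(tert-butyldimethylsilyloxy)-7-methyl-8-oxo-3-[(E)-prop-1-enyl]-5,6,7,8-tetrahydro-1H-isochromen-7-yl 2,4-dihydroxy-6-methylbenzoate, via acylketene 21 (not isolated), via triketo ester 22 (not isolated)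
Conditions: 17 in PhMe, 110 °C, 20 (2.5 equiv) added slowly by syringe pump; cool; K2CO3, CH2Cl2–i-PrOH, rt; then AcOH
Reagents that add atoms: none
Why: Retro-[4+2] loss of acetone from 20 gives the linear acylketene 21, and the O7–H bond adds to it through a planar pseudopericyclic transition state of little steric demand, giving after tautomerisation the triketo ester 22. The closest known reaction type is the thermolysis of diketo-dioxinones in the presence of alcohols, tertiary ones included, followed by biomimetic aromatisation to resorcylate esters. The benzene ring closes by a 6-(enolendo)-exo-trig aldol addition of the C1′ enolate to the terminal C6′ methyl ketone, and loss of water and enolisation make it irreversible. No stereocentre is formed, and C6 and C7 are spectators because neither of their C–O bonds is broken. For the capture, O7–H is the only hydroxyl because O6 is silylated, the C3=C4 enol ether is part of a doubly vinylogous ester and so a poor [4+2] partner for 21, and slow addition of 20 to hot concentrated 17 keeps 21 from being consumed by its own enolised side chain or by dimerisation. For the closure, the C3′ and C5′ methylenes between two ketones are the more acidic ones, but the enolates equilibrate and only C1′ has an unhindered six-ring aldol partner, whereas Claisen attack of C5′ on the crowded ester carbonyl and Knoevenagel attack of C1′ on the electron-rich, flanked C8 carbonyl should be slower.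

Step 14
Reactants: 23 orsellinate ester
Product: 24 4′-O-triisopropylsilyl ether of 23
Conditions: TIPSCl (1.1 equiv), imidazole, DMF, 0 °C
Reagents that add atoms: triisopropylsilyl chloride, CC(C)[Si](Cl)(C(C)C)C(C)C
Why: Chemoselective silylation: the C2′ hydroxyl is tied up in a hydrogen bond to the ester carbonyl and flanked by the acyl group, so the bulky chlorosilane should take only the free C4′ phenol, and triisopropylsilyl is chosen because an aryl silyl ether para to an ester must survive carbonate in step 15.

Step 15
Reactants: 24 4′-O-TIPS ester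
Product: 25 2′-O-methyl ether of 24
Conditions: MeI, K2CO3, dry acetone, rt to 40 °C
Reagents that add atoms: iodomethane, CI
Why: Williamson O-methylation of the remaining salicylate-type phenol, run with a heterogeneous weak base in an aprotic solvent so that neither the aryl silyl ether is solvolysed nor the C5 protons of the vinylogous system are removed.

Step 16
Reactants: 25 fully protected ester
Product: 26 target CNP0187389.2
Conditions: HF·pyridine, pyridine–THF, 0 °C to rt
Reagents that add atoms: none
Why: Fluoride-driven cleavage of both Si–O bonds in a buffered, slightly acidic medium, in which the di-ortho-substituted ester should not migrate from O7 to the freed cis O6 hydroxyl and the doubly vinylogous ester of the core is not hydrolysed.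

**Compound list**

1 | (R)-carvone | CC1=CC[C@H](CC1=O)C(C)=C | starting material
2 | (1R,5R)-cis-carveol | CC1=CC[C@H](C[C@H]1O)C(C)=C | intermediate
3 | (1R,2R,4S,6S)-1-methyl-4-(prop-1-en-2-yl)-7-oxabicyclo[4.1.0]heptan-2-ol (all-cis epoxy alcohol) | C[C@]12O[C@H]1C[C@H](C[C@H]2O)C(C)=C | intermediate
4 | O6-tert-butyldimethylsilyl ether of 3 | C[C@]12O[C@H]1C[C@H](C[C@H]2O[Si](C)(C)C(C)(C)C)C(C)=C | intermediate
5 | methoxy hydroperoxide (isopropenyl replaced by 2-hydroperoxy-2-methoxyethan-2-yl; new centre undefined) | C[C@]12O[C@H]1C[C@H](C[C@H]2O[Si](C)(C)C(C)(C)C)C(C)(OC)OO | intermediate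
6 | TEMPO ether at C4a (both C4a epimers) | C[C@]12O[C@H]1CC(C[C@H]2O[Si](C)(C)C(C)(C)C)ON1C(C)(C)CCCC1(C)C | intermediate
7 | 5-(tert-butyldimethylsilyloxy)-6-methyl-7-oxabicyclo[4.1.0]heptan-3-one (silyloxy cis to epoxide oxygen) | C[C@]12O[C@H]1CC(=O)C[C@H]2O[Si](C)(C)C(C)(C)C | intermediate
8 | (4S,5R)-5-(tert-butyldimethylsilyloxy)-4-hydroxy-4-methylcyclohex-2-en-1-one | O=C1C=C[C@](C)(O)[C@H](O[Si](C)(C)C(C)(C)C)C1 | intermediate
9 | (4S,5R)-5-(tert-butyldimethylsilyloxy)-4-methyl-4-(trimethylsilyloxy)cyclohex-2-en-1-one | O=C1C=C[C@](C)(O[Si](C)(C)C)[C@H](O[Si](C)(C)C(C)(C)C)C1 | intermediate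
10 | (4S,5R)-5-(tert-butyldimethylsilyloxy)-2-iodo-4-methyl-4-(trimethylsilyloxy)cyclohex-2-en-1-one | O=C1C(I)=C[C@](C)(O[Si](C)(C)C)[C@H](O[Si](C)(C)C(C)(C)C)C1 | intermediate
11 | (E)-pent-3-en-1-yne | C/C=C/C#C | starting material
12 | lithium (E)-pent-3-en-1-yn-1-ide | [Li]C#C/C=C/C | intermediate
13 | (4S,5R)-5-(tert-butyldimethylsilyloxy)-2-iodo-4-methyl-1-[(E)-pent-3-en-1-ynyl]-4-(trimethylsilyloxy)cyclohex-2-en-1-ol (C1 epimers) | C/C=C/C#CC1(O)C(I)=C[C@](C)(O[Si](C)(C)C)[C@H](O[Si](C)(C)C(C)(C)C)C1 | intermediate
14 | (5R,6R)-5-(tert-butyldimethylsilyloxy)-2-iodo-6-methyl-3-[(E)-pent-3-en-1-ynyl]-6-(trimethylsilyloxy)cyclohex-2-en-1-one | C/C=C/C#CC1=C(I)C(=O)[C@](C)(O[Si](C)(C)C)[C@H](O[Si](C)(C)C(C)(C)C)C1 | intermediate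
15 | (5R,6R)-5-(tert-butyldimethylsilyloxy)-2-(hydroxymethyl)-6-methyl-3-[(E)-pent-3-en-1-ynyl]-6-(trimethylsilyloxy)cyclohex-2-en-1-one | C/C=C/C#CC1=C(CO)C(=O)[C@](C)(O[Si](C)(C)C)[C@H](O[Si](C)(C)C(C)(C)C)C1 | intermediate
16 | dienaminone: 15 with Et2N–H added across the alkyne, nitrogen on C3 (C3=C4 geometry undefined) | C/C=C/C(=CC1=C(CO)C(=O)[C@](C)(O[Si](C)(C)C)[C@H](O[Si](C)(C)C(C)(C)C)C1)N(CC)CC | intermediate
17 | (6R,7R)-6-(tert-butyldimethylsilyloxy)-7-hydroxy-7-methyl-3-[(E)-prop-1-enyl]-5,6,7,8-tetrahydro-1H-isochromen-8-one | C/C=C/C1=CC2=C(CO1)C(=O)[C@](C)(O)[C@H](O[Si](C)(C)C(C)(C)C)C2 | intermediate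
18 | 2,2,6-trimethyl-4H-1,3-dioxin-4-one | CC1=CC(=O)OC(C)(C)O1 | starting material
19 | 2,2-dimethyl-6-(2-oxopropyl)-4H-1,3-dioxin-4-one | CC(=O)CC1=CC(=O)OC(C)(C)O1 | intermediate
20 | 2,2-dimethyl-6-(2,4-dioxopentyl)-4H-1,3-dioxin-4-one | CC(=O)CC(=O)CC1=CC(=O)OC(C)(C)O1 | intermediate
21 | 3,5,7-trioxooct-1-en-1-one (acylketene) | CC(=O)CC(=O)CC(=O)C=C=O | intermediate
22 | O7 3,5,7-trioxooctanoate of 17 | C/C=C/C1=CC2=C(CO1)C(=O)[C@](C)(OC(=O)CC(=O)CC(=O)CC(C)=O)[C@H](O[Si](C)(C)C(C)(C)C)C2 | intermediate
23 | O7 2,4-dihydroxy-6-methylbenzoate of 17 (6R,7R) | C/C=C/C1=CC2=C(CO1)C(=O)[C@](C)(OC(=O)c1c(C)cc(O)cc1O)[C@H](O[Si](C)(C)C(C)(C)C)C2 | intermediate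
24 | O7 2-hydroxy-6-methyl-4-(triisopropylsilyloxy)benzoate of 17 (6R,7R) | C/C=C/C1=CC2=C(CO1)C(=O)[C@](C)(OC(=O)c1c(C)cc(O[Si](C(C)C)(C(C)C)C(C)C)cc1O)[C@H](O[Si](C)(C)C(C)(C)C)C2 | intermediate
25 | O7 2-methoxy-6-methyl-4-(triisopropylsilyloxy)benzoate of 17 (6R,7R) | C/C=C/C1=CC2=C(CO1)C(=O)[C@](C)(OC(=O)c1c(C)cc(O[Si](C(C)C)(C(C)C)C(C)C)cc1OC)[C@H](O[Si](C)(C)C(C)(C)C)C2 | intermediate
26 | (6R,7R)-6-hydroxy-7-methyl-8-oxo-3-[(E)-prop-1-enyl]-5,6,7,8-tetrahydro-1H-isochromen-7-yl 4-hydroxy-2-methoxy-6-methylbenzoate (CNP0187389.2) | C/C=C/C1=CC2=C(CO1)C(=O)[C@](C)(OC(=O)c1c(C)cc(O)cc1OC)[C@H](O)C2 | target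

**Step count and risks**

Total steps: 16. Longest linear sequence: 14 (steps 1–10 and 13–16).

Steps most likely to fail:

- **Step 13.**
  - What may go wrong: addition of the crowded tertiary α-ketol hydroxyl may be outrun by lactonisation of the acylketene through its own enolised side chain and by ketene dimerisation. After capture, base may trigger Claisen-type closure with loss of the alkoxide, or Knoevenagel lactonisation onto C8, instead of the aldol.
  - Fallback (from 17, rejoining at 25; steps 14 and 15 are skipped): the arene is made first and delivered as a linear acylium ion.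
    - Commercial 2,4-dihydroxy-6-methylbenzaldehyde is silylated at its free para hydroxyl (TIPSCl, imidazole) to 2-hydroxy-6-methyl-4-(triisopropylsilyloxy)benzaldehyde F1.
    - F1 is methylated (MeI, K2CO3, acetone) to 2-methoxy-6-methyl-4-(triisopropylsilyloxy)benzaldehyde F2.
    - F2 is oxidised (Pinnick oxidation: NaClO2, NaH2PO4, 2-methylbut-2-ene) to 2-methoxy-6-methyl-4-(triisopropylsilyloxy)benzoic acid F3.
    - Trifluoroacetic anhydride turns F3 into 2-methoxy-6-methyl-4-(triisopropylsilyloxy)benzoyl trifluoroacetate F4.
    - The electron-rich, di-ortho-substituted aroyl group of F4 should ionise and acylate O7 of 17 (2,6-di-tert-butylpyridine, CH2Cl2) to give 25.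

- **Step 8.**
  - What may go wrong: the [3,3] shift toward C8, which lies next to the quaternary C7, may be slow. This would leave time for ionisation of the doubly activated tertiary alcohol, for elimination toward an arene, and for acid-induced loss of the trimethylsilyl group.
  - Fallback (from 13, rejoining at 14): the allylic shift and the oxidation are separated.
    - Catalytic Ph3SiOReO3 in Et2O at low temperature equilibrates 13 to the thermodynamically preferred conjugated secondary allylic alcohol, the C8-carbinol analogue of 14 (both C8 epimers) F5.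
    - Dess–Martin periodinane buffered with NaHCO3 then oxidises F5 to 14.

- **Step 9.**
  - What may go wrong: transfer of the hydroxymethyl group to the crowded tetrasubstituted vinylpalladium species may be slow, which allows protodeiodination. The freshly formed (Z)-enynol may also undergo premature metal-induced 5-exo closure and aromatisation to a furan.
  - Fallback (from 14, rejoining at 16): the alkyne is masked before the alcohol is introduced.
    - Et2NH is added to 14 first, giving the 2-iodo dienaminone (14 with Et2N–H added across the alkyne, nitrogen on C3) F6.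
    - The hydroxymethyl Stille coupling is run on F6 and delivers 16.
    - The acid stage of step 10 then closes 16 to 17.

**Further compounds**

F1 | step 13 | 2-hydroxy-6-methyl-4-(triisopropylsilyloxy)benzaldehyde | Cc1cc(O[Si](C(C)C)(C(C)C)C(C)C)cc(O)c1C=O
F2 | step 13 | 2-methoxy-6-methyl-4-(triisopropylsilyloxy)benzaldehyde | COc1cc(O[Si](C(C)C)(C(C)C)C(C)C)cc(C)c1C=O
F3 | step 13 | 2-methoxy-6-methyl-4-(triisopropylsilyloxy)benzoic acid | COc1cc(O[Si](C(C)C)(C(C)C)C(C)C)cc(C)c1C(O)=O
F4 | step 13 | 2-methoxy-6-methyl-4-(triisopropylsilyloxy)benzoyl trifluoroacetate | COc1cc(O[Si](C(C)C)(C(C)C)C(C)C)cc(C)c1C(=O)OC(=O)C(F)(F)F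
F5 | step 8 | C8-carbinol analogue of 14 (both C8 epimers) | C/C=C/C#CC1=C(I)C(O)[C@](C)(O[Si](C)(C)C)[C@H](O[Si](C)(C)C(C)(C)C)C1
F6 | step 9 | 2-iodo dienaminone (14 with Et2N–H added across the alkyne, nitrogen on C3) | C/C=C/C(=CC1=C(I)C(=O)[C@](C)(O[Si](C)(C)C)[C@H](O[Si](C)(C)C(C)(C)C)C1)N(CC)CC
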